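**Retrosynthetic overview**
1. The C10–C11 bond (ring CH2 to the enone β-carbon) is made last by a 10-endo-dig radical macrocyclization of the primary iodide 25 onto its ynone. This closes the ten-membered ring and sets the 9Z enone in one step.
2. 25 comes from an indium Barbier allylation of α-acyloxy aldehyde 23 with bromomethyl butenolide 9 (C3a–C4 bond, exo-methylene, C3a and C4 set, O4 born free next to the already acylated O5).
3. 23 comes from cis-lactone 18, 1-propynyllithium and epoxyangelic acid 4, then ozonolysis. 18 comes from Brown syn-crotylation of crotonaldehyde (C5, C6), hydroboration and oxidative lactonization.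
4. 9 comes from ring-closing metathesis of the 2-(bromomethyl)acrylate of (S)-1-iodobut-3-en-2-ol (C11a from the chiral pool). 4 comes from angelic acid by Sharpless epoxidation.
5. Ring order: butenolide first (metathesis), ten-membered carbocycle last. Lactone 18 is a temporary ring that the acetylide opens again.

Assumption: locants are those of the cyclodeca[b]furan skeleton of the target (O1, C2, C3, C3a, C4 to C11, C11a), and (S)-but-3-ene-1,2-diol, angelic acid and 1-propynyllithium are taken as purchasable.

**Fragment 1: the acid**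

Step 1
Reactants: 1 angelic acid, (2Z)-2-methylbut-2-enoic acid
Product: 2 (2Z)-2-methylbut-2-en-1-ol
Conditions: LiAlH4, Et2O, 0 °C to rt
Reagents that add atoms: none
Why: LiAlH4 reduction of the carboxylic acid gives the allylic alcohol without touching or isomerising the trisubstituted Z-alkene.

Step 2
Reactants: 2 (2Z)-2-methylbut-2-en-1-ol
Product: 3 [(2R,3S)-2,3-dimethyloxiran-2-yl]methanol
Conditions: Ti(OiPr)4 (10 mol%), D-(−)-diethyl tartrate (12 mol%), t-BuOOH, 4 Å MS, CH2Cl2, −20 °C
Reagents that add atoms: tert-butyl hydroperoxide, CC(C)(C)OO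
Why: Sharpless asymmetric epoxidation with the D-(−)-tartrate delivers oxygen to the alkene face that gives the (2R,3S)-epoxide, and the cis relation of CH2OH and the C3 methyl is carried over from the Z-alkene.

Step 3
Reactants: 3 [(2R,3S)-2,3-dimethyloxiran-2-yl]methanol
Product: 4 (2S,3S)-2,3-dimethyloxirane-2-carboxylic acid
Conditions: RuCl3 hydrate (2 mol%), NaIO4, CCl4/MeCN/H2O, rt
Reagents that add atoms: water, O
Why: RuO4 formed catalytically from RuCl3 and NaIO4 oxidises the primary alcohol to the acid without opening the epoxide (Sharpless ruthenium oxidation); C2 changes from R to S only through the priority change.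

**Fragment 2: the butenolide**

Step 4
Reactants: 5 (2S)-but-3-ene-1,2-diol
Product: 6 (2S)-1-iodobut-3-en-2-ol
Conditions: I2, PPh3, imidazole, CH2Cl2, 0 °C
Reagents that add atoms: iodine, II
Why: Appel-type iodination takes the primary hydroxyl much faster than the secondary allylic one at 0 °C, so the stereocentre (the later C11a) is untouched.

Step 5
Reactants: 6 (2S)-1-iodobut-3-en-2-ol; 7 2-(bromomethyl)prop-2-enoic acid
Product: 8 (2S)-1-iodobut-3-en-2-yl 2-(bromomethyl)prop-2-enoate
Conditions: DCC, DMAP (5 mol%), CH2Cl2, 0 °C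
Reagents that add atoms: none
Why: Steglich esterification acylates the secondary alcohol under neutral conditions, so the iodohydrin does not close to an epoxide and the allylic bromide survives.

Step 6
Reactants: 8 (2S)-1-iodobut-3-en-2-yl 2-(bromomethyl)prop-2-enoate
Product: 9 (5S)-3-(bromomethyl)-5-(iodomethyl)furan-2(5H)-one
Conditions: second-generation Grubbs catalyst RuCl2(=CHPh)(SIMes)(PCy3) (5 mol%), toluene, 80 °C
Reagents that add atoms: none
Why: Ring-closing metathesis between the vinyl group and the 1,1-disubstituted acrylate closes the butenolide with loss of ethene; alkyl and allyl halides are tolerated and C5 is not involved.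

**Fragment 3: the aldehyde**

Step 7
Reactants: 10 cis-but-2-ene; 11 (2E)-but-2-enal
Product: 15 (3S,4S,5E)-3-methylhepta-1,5-dien-4-ol, via crotylpotassium 12 (not isolated), via crotylborane 13 (not isolated), via borinate 14 (not isolated)
Conditions: n-BuLi, KOt-Bu, THF, −78 to −45 °C; (+)-Ipc2BOMe, −78 °C; BF3·OEt2; then 11, −78 °C; NaOH, H2O2
Reagents that add atoms: none
Why: Brown asymmetric crotylboration: Schlosser metalation keeps the Z geometry, the closed chair transition state turns the Z-crotyl unit into the 3,4-syn product, and the isopinocampheyl groups from (+)-Ipc2BOMe direct attack to the aldehyde face that gives 4S and hence 3S (the later C5 and C6).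

Step 8
Reactants: 15 (3S,4S,5E)-3-methylhepta-1,5-dien-4-ol
Product: 17 (3S,4R,5E)-3-methylhept-5-ene-1,4-diol, via organoborane 16 (not isolated)
Conditions: 9-BBN (2.2 equiv), THF, 0 °C to rt; NaOH, H2O2
Reagents that add atoms: hydrogen peroxide, OO
Why: Hydroboration–oxidation with 9-BBN is anti-Markovnikov and selective for the terminal vinyl group over the 1,2-disubstituted alkene; no stereocentre is touched (C4 becomes R only by priority change).

Step 9
Reactants: 17 (3S,4R,5E)-3-methylhept-5-ene-1,4-diol
Product: 18 (4S,5R)-4-methyl-5-[(1E)-prop-1-en-1-yl]oxolan-2-one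
Conditions: TEMPO (10 mol%), PhI(OAc)2, CH2Cl2, rt
Reagents that add atoms: none
Why: TEMPO/PhI(OAc)2 oxidative lactonization oxidises the primary alcohol selectively and the 1,4-diol ends as the γ-lactone, cis-4,5 because both centres are carried over unchanged.

Step 10
Reactants: 18 (4S,5R)-4-methyl-5-[(1E)-prop-1-en-1-yl]oxolan-2-one; 19 1-propynyllithium
Product: 20 (6S,7R,8E)-7-hydroxy-6-methyldec-8-en-2-yn-4-one
Conditions: THF, −78 °C; AcOH quench at −78 °C
Reagents that add atoms: none
Why: Acetylide addition to the lactone stops at the ketone stage because the tetrahedral lithium alkoxide survives at −78 °C until the quench, giving the ynone and freeing the later O5 as the only hydroxyl.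

Step 11
Reactants: 20 (6S,7R,8E)-7-hydroxy-6-methyldec-8-en-2-yn-4-one; 4 (2S,3S)-2,3-dimethyloxirane-2-carboxylic acid
Product: 21 (2E,4R,5S)-5-methyl-7-oxodec-2-en-8-yn-4-yl (2S,3S)-2,3-dimethyloxirane-2-carboxylate
Conditions: DCC, DMAP (10 mol%), CH2Cl2, 0 °C to rt
Reagents that add atoms: none
Why: Steglich esterification of the single free secondary alcohol installs the epoxyangelate on O5 before O4 exists, so the two oxygens never need to be told apart; no stereocentre is touched.

Step 12
Reactants: 21 (2E,4R,5S)-5-methyl-7-oxodec-2-en-8-yn-4-yl (2S,3S)-2,3-dimethyloxirane-2-carboxylate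
Product: 23 (2R,3S)-3-methyl-1,5-dioxooct-6-yn-2-yl (2S,3S)-2,3-dimethyloxirane-2-carboxylate, via ozonide 22 (not isolated)
Conditions: O3, CH2Cl2, −78 °C (stopped at consumption of 21); Me2S, −78 °C to rt
Reagents that add atoms: ozone, [O-][O+]=O
Why: Ozonolysis cleaves the electron-rich disubstituted alkene much faster than the electron-poor ynone triple bond, and the α-acyloxy aldehyde is used crude to avoid epimerisation at C2.

**Union and ring closure**

Step 13
Reactants: 23 (2R,3S)-3-methyl-1,5-dioxooct-6-yn-2-yl (2S,3S)-2,3-dimethyloxirane-2-carboxylate; 9 (5S)-3-(bromomethyl)-5-(iodomethyl)furan-2(5H)-one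
Product: 25 (1R,2R,3S)-1-hydroxy-1-[(2S,3R)-2-(iodomethyl)-4-methylidene-5-oxooxolan-3-yl]-3-methyl-5-oxooct-6-yn-2-yl (2S,3S)-2,3-dimethyloxirane-2-carboxylate, via allylindium 24 (not isolated)
Conditions: In powder, THF/H2O (1:1), rt
Reagents that add atoms: none
Why: Indium-mediated Barbier allylation: the allylindium reacts through its γ-carbon (ring C4 of 9, the later C3a) on the face anti to the CH2I group (trans lactone), its ring-locked E-type allyl unit passes through a chair transition state that places carbinol and ring carbon anti (the later 4R), the double bond moves to the exo-methylene, and this reagent control is expected to override the small opposite Felkin preference of the α-acyloxy aldehyde; indium leaves the primary iodide, the ynone and the esters alone.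

Step 14
Reactants: 25 (1R,2R,3S)-1-hydroxy-1-[(2S,3R)-2-(iodomethyl)-4-methylidene-5-oxooxolan-3-yl]-3-methyl-5-oxooct-6-yn-2-yl (2S,3S)-2,3-dimethyloxirane-2-carboxylate
Product: 26 (3aR,4R,5R,6S,9Z,11aR)-4-hydroxy-6,10-dimethyl-3-methylidene-2,8-dioxo-2,3,3a,4,5,6,7,8,11,11a-decahydrocyclodeca[b]furan-5-yl (2S,3S)-2,3-dimethyloxirane-2-carboxylate (CNP0227299.2)
Conditions: (TMS)3SiH (1.3 equiv), AIBN (0.3 equiv), benzene, 80 °C, both added by syringe pump over 12 h, final 1 mM
Reagents that add atoms: none
Why: Proposed new method: the silyl radical abstracts iodine from C11 and the nucleophilic primary radical adds to the β-carbon (C10) of the ynone in a 10-endo-dig radical macrocyclization (closest known type: endo radical macrocyclizations of ω-iodoalkyl enones and ynones to 12- to 16-membered rings), the α-keto vinyl radical is then reduced by the silane inside the ring where the ring-cis 9Z enone is the low-strain geometry, 5-endo attack on the exo-methylene is geometrically disfavoured, and no existing stereocentre is involved.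

**Compound list**
1 | angelic acid, (2Z)-2-methylbut-2-enoic acid | C/C=C(/C)C(=O)O | starting material
2 | (2Z)-2-methylbut-2-en-1-ol | C/C=C(/C)CO | intermediate
3 | [(2R,3S)-2,3-dimethyloxiran-2-yl]methanol | OC[C@@]1(C)O[C@H]1C | intermediate
4 | (2S,3S)-2,3-dimethyloxirane-2-carboxylic acid (epoxyangelic acid) | OC(=O)[C@@]1(C)O[C@H]1C | intermediate
5 | (2S)-but-3-ene-1,2-diol | OC[C@@H](O)C=C | starting material
6 | (2S)-1-iodobut-3-en-2-ol | IC[C@@H](O)C=C | intermediate
7 | 2-(bromomethyl)prop-2-enoic acid | C=C(CBr)C(=O)O | starting material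
8 | (2S)-1-iodobut-3-en-2-yl 2-(bromomethyl)prop-2-enoate | C=C(CBr)C(=O)O[C@H](CI)C=C | intermediate
9 | (5S)-3-(bromomethyl)-5-(iodomethyl)furan-2(5H)-one | BrCC1=C[C@@H](CI)OC1=O | intermediate
10 | cis-but-2-ene | C/C=C\C | starting material
11 | (2E)-but-2-enal (crotonaldehyde) | C/C=C/C=O | starting material
12 | (Z)-crotylpotassium | C/C=C\C[K] | intermediate
13 | (Z)-but-2-en-1-ylbis(isopinocampheyl)borane, isopinocampheyl groups of the (+)-Ipc2BOMe series | C/C=C\CB([C@H]1C[C@H]2C[C@@H]([C@@H]1C)C2(C)C)[C@H]1C[C@H]2C[C@@H]([C@@H]1C)C2(C)C | intermediate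
14 | bis(isopinocampheyl)borinate ester of 15 | C=C[C@H](C)[C@@H](OB([C@H]1C[C@H]2C[C@@H]([C@@H]1C)C2(C)C)[C@H]1C[C@H]2C[C@@H]([C@@H]1C)C2(C)C)/C=C/C | intermediate
15 | (3S,4S,5E)-3-methylhepta-1,5-dien-4-ol | C=C[C@H](C)[C@@H](O)/C=C/C | intermediate
16 | C1-(9-borabicyclo[3.3.1]nonan-9-yl) alkylborane and O4-(9-borabicyclo[3.3.1]nonan-9-yl) borinate of 15 | B1(C2CCCC1CCC2)CC[C@H](C)[C@@H](OB1C2CCCC1CCC2)/C=C/C | intermediate
17 | (3S,4R,5E)-3-methylhept-5-ene-1,4-diol | OCC[C@H](C)[C@@H](O)/C=C/C | intermediate
18 | (4S,5R)-4-methyl-5-[(1E)-prop-1-en-1-yl]oxolan-2-one (cis) | O=C1C[C@H](C)[C@@H](O1)/C=C/C | intermediate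
19 | 1-propynyllithium | [Li]C#CC | starting material
20 | (6S,7R,8E)-7-hydroxy-6-methyldec-8-en-2-yn-4-one | CC#CC(=O)C[C@H](C)[C@@H](O)/C=C/C | intermediate
21 | (2E,4R,5S)-5-methyl-7-oxodec-2-en-8-yn-4-yl (2S,3S)-2,3-dimethyloxirane-2-carboxylate | CC#CC(=O)C[C@H](C)[C@@H](OC(=O)[C@@]1(C)O[C@H]1C)/C=C/C | intermediate
22 | ozonide (5-methyl-1,2,4-trioxolan-3-yl compound) of 21, mixture of trioxolane diastereomers | CC#CC(=O)C[C@H](C)[C@@H](OC(=O)[C@@]1(C)O[C@H]1C)C1OOC(C)O1 | intermediate
23 | (2R,3S)-3-methyl-1,5-dioxooct-6-yn-2-yl (2S,3S)-2,3-dimethyloxirane-2-carboxylate | CC#CC(=O)C[C@H](C)[C@@H](OC(=O)[C@@]1(C)O[C@H]1C)C=O | intermediate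
24 | [(5S)-5-(iodomethyl)-2-oxo-2,5-dihydrofuran-3-yl]methylindium dibromide (formal monomer of the allylindium sesquibromide) | Br[In](Br)CC1=C[C@@H](CI)OC1=O | intermediate
25 | (1R,2R,3S)-1-hydroxy-1-[(2S,3R)-2-(iodomethyl)-4-methylidene-5-oxooxolan-3-yl]-3-methyl-5-oxooct-6-yn-2-yl (2S,3S)-2,3-dimethyloxirane-2-carboxylate | C=C1C(=O)O[C@H](CI)[C@H]1[C@@H](O)[C@H](OC(=O)[C@@]2(C)O[C@H]2C)[C@@H](C)CC(=O)C#CC | intermediate
26 | (3aR,4R,5R,6S,9Z,11aR)-4-hydroxy-6,10-dimethyl-3-methylidene-2,8-dioxo-2,3,3a,4,5,6,7,8,11,11a-decahydrocyclodeca[b]furan-5-yl (2S,3S)-2,3-dimethyloxirane-2-carboxylate | C=C1C(=O)O[C@@H]2C/C(C)=C\C(=O)C[C@H](C)[C@@H](OC(=O)[C@@]3(C)O[C@H]3C)[C@H](O)[C@@H]12 | target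

**Step count and risks**
Total: 14 steps (3 for the acid, 3 for the butenolide, 6 for the aldehyde, 2 for union and ring closure). Longest linear sequence: 8 steps (steps 7 to 14).

Most likely to fail, in this order:

Step 14. The ten-membered closure is slow. The C11 radical can instead be reduced, take the C5 hydrogen by a 1,5-shift, or undergo a 1,2-acyloxy shift. The C4 hydroxyl may also mask the ynone as a six-membered hemiketal. The fallback sets out from 25 and forms the same C10–C11 bond by a different reaction. Anti-hydroiodination of the ynone (NaI, AcOH, MeCN, 0 °C) gives the (Z)-β-iodo enone F1, with iodine cis to the carbonyl so that the 9Z geometry is fixed before ring closure. A reductive vinyl–alkyl coupling with zerovalent nickel made in the flask (NiBr2(dme), 4,4'-di-tert-butyl-2,2'-bipyridine, Zn, DMA, high dilution) then joins the vinyl and alkyl iodides with retention of geometry and comes back to the route at 26.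

Step 13. The reagent-controlled allylation is mismatched with the Felkin preference of the aldehyde, and 23 is prone to epimerise. The fallback sets out from 20. Ozonolysis as in step 12 gives the free α-hydroxy aldehyde F2. Indium allylation with 9 in water then runs under chelation control by the free hydroxyl, which favours the same 4,5-syn product as the reagent, and gives the diol F3. Esterification with 4 (DCC, DMAP, −20 °C) is aimed at O5, since the C4 hydroxyl sits next to the ring carbon and is hydrogen-bonded to the lactone. This comes back to the route at 25. The price is a regioselectivity question that the main route avoids.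

Step 11. A hindered α-quaternary acid meets a hindered secondary alcohol, and DMAP can add to the ynone. The fallback sets out from 18 and makes the ester before the ynone exists. Aminolysis of the lactone (MeNHOMe·HCl, AlMe3, CH2Cl2) gives the hydroxy Weinreb amide F4. Yamaguchi esterification with 4 (2,4,6-trichlorobenzoyl chloride, Et3N, then DMAP, toluene) gives the ester amide F5. 1-Propynylmagnesium bromide (THF, −20 °C) converts the amide into the ynone and comes back to the route at 21, one step longer.

**Further compounds**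
F1 | step 14 | (1R,2R,3S,6Z)-1-hydroxy-7-iodo-1-[(2S,3R)-2-(iodomethyl)-4-methylidene-5-oxooxolan-3-yl]-3-methyl-5-oxooct-6-en-2-yl (2S,3S)-2,3-dimethyloxirane-2-carboxylate | C=C1C(=O)O[C@H](CI)[C@H]1[C@@H](O)[C@H](OC(=O)[C@@]2(C)O[C@H]2C)[C@@H](C)CC(=O)/C=C(/C)I
F2 | step 13 | (2R,3S)-2-hydroxy-3-methyl-5-oxooct-6-ynal | CC#CC(=O)C[C@H](C)[C@@H](O)C=O
F3 | step 13 | (4R,5S)-4-[(1R,2R,3S)-1,2-dihydroxy-3-methyl-5-oxooct-6-yn-1-yl]-5-(iodomethyl)-3-methylideneoxolan-2-one | C=C1C(=O)O[C@H](CI)[C@H]1[C@@H](O)[C@H](O)[C@@H](C)CC(=O)C#CC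
F4 | step 11 | (3S,4R,5E)-4-hydroxy-N-methoxy-N,3-dimethylhept-5-enamide | CON(C)C(=O)C[C@H](C)[C@@H](O)/C=C/C
F5 | step 11 | (2E,4R,5S)-7-[methoxy(methyl)amino]-5-methyl-7-oxohept-2-en-4-yl (2S,3S)-2,3-dimethyloxirane-2-carboxylate | CON(C)C(=O)C[C@H](C)[C@@H](OC(=O)[C@@]1(C)O[C@H]1C)/C=C/C
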